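The C2-symmetric, all-trans tetrahydrofuran ring (O1, C2–C5; aryl on C2 and C5, CH2OH on C3 and C4) is cut at C2–C3 and C4–C5. This gives an ArCH–O–CHAr carbonyl ylide (C2–O1–C5) and a fumaric acid unit (C3–C4). Irradiation opens the C–C bond of a racemic trans-2,3-diaryloxirane to the exo,endo ylide, which adds across a C2-symmetric fumaroyl bis(oxazolidinone). One operation closes the ring, forms two C–C bonds and sets all four stereocentres. The precursors are the bis-silylated trans-oxirane made from vanillin and the Mg(II)-chelated, (S)-valinol-derived bis-imide. Reductive auxiliary removal and desilylation complete the synthesis.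

Key step: step 5

Assumption: the target SMILES is read as the all-trans (2R,3S,4S,5R) isomer, numbered O1, C2(Ar), C3(CH2OH), C4(CH2OH), C5(Ar); the descriptors at C3/C4 change to R,R in the diacyl compounds only because the CIP priorities change.

Step 1
Reactants: 1 vanillin
Product: 2 4-(tert-butyldimethylsilyloxy)-3-methoxybenzaldehyde
Conditions: TBSCl, imidazole, DMF, rt
Reagents that add atoms: tert-butyldimethylsilyl chloride, CC(C)(C)[Si](C)(C)Cl
Why: Imidazole-promoted O-silylation of the phenol (substitution at silicon) leaves the aldehyde untouched, and a silyl ether is chosen because it has no photo-Fries pathway and is later removed without hydrogenolysis of the benzylic C–O bonds.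

Step 2
Reactants: 2 4-(tert-butyldimethylsilyloxy)-3-methoxybenzaldehyde (two equivalents)
Product: 3 (E)-1,2-bis[4-(tert-butyldimethylsilyloxy)-3-methoxyphenyl]ethene
Conditions: TiCl4, Zn, pyridine, THF, 0 °C then reflux; crystallisation to remove any Z isomer
Reagents that add atoms: none
Why: McMurry reductive coupling of an aromatic aldehyde on low-valent titanium should give the symmetrical stilbene in the thermodynamically preferred E geometry, with pyridine buffering the Lewis-acidic chlorides so that the aryl silyl ethers stay in place.

Step 3
Reactants: 3 (E)-1,2-bis[4-(tert-butyldimethylsilyloxy)-3-methoxyphenyl]ethene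
Product: 4 (±)-trans-2,3-bis[4-(tert-butyldimethylsilyloxy)-3-methoxyphenyl]oxirane
Conditions: DMDO (acetone solution), acetone, −20 to 0 °C; evaporation only, no silica, used promptly
Reagents that add atoms: dimethyldioxirane, CC1(C)OO1
Why: Dioxirane epoxidation transfers oxygen in a concerted, stereospecific syn fashion, so the E-alkene becomes the racemic trans-oxirane, and the neutral medium with only a volatile co-product spares this acid-labile, electron-rich oxirane any acid or chromatography.

Step 4
Reactants: 5 (S)-4-isopropyl-2-oxazolidinone (two equivalents); 6 fumaryl chloride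
Product: 8 N,N'-fumaroylbis[(S)-4-isopropyloxazolidin-2-one], via lithium (S)-4-isopropyl-2-oxooxazolidin-3-ide 7 (not isolated)
Conditions: n-BuLi, THF, −78 °C; then 6 (0.5 equiv), −78 to 0 °C
Reagents that add atoms: none
Why: N-Acylation of the lithiated oxazolidinone by the bis(acid chloride) (addition–elimination) should give the C2-symmetric bis-imide with the E-alkene and both auxiliary stereocentres untouched.

Step 5
Reactants: 4 (±)-trans-2,3-bis[4-(tert-butyldimethylsilyloxy)-3-methoxyphenyl]oxirane; 8 N,N'-fumaroylbis[(S)-4-isopropyloxazolidin-2-one]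
Product: 10 all-trans (2R,3R,4R,5R)-2,5-bis[4-(tert-butyldimethylsilyloxy)-3-methoxyphenyl]tetrahydrofuran-3,4-dicarbonyl bis[(S)-4-isopropyloxazolidin-2-one], via exo,endo carbonyl ylide 9 (not isolated)
Conditions: hν (280–300 nm, FEP flow coil), 8 in fivefold excess premixed at 0.1 M with Mg(NTf2)2 (one Mg per imide unit), stream of 4 merged at the coil inlet, degassed dry MeCN–EtOAc, −30 °C; aq. NaHCO3/EDTA; chromatography on Et3N-deactivated silica (surplus 8 recovered)
Reagents that add atoms: none
Why: Excitation of the aryl chromophore of 4 breaks the oxirane C–C bond in the disrotatory sense that orbital symmetry allows for an excited four-electron, three-centre system, so either enantiomer of the trans-oxirane gives the same planar, achiral exo,endo ylide 9, which adds suprafacially on both partners ([π4s+π2s]) to the C=C bond of 8 in a 1:1 addition that loses no atoms. The closest known reaction types are the trapping of photogenerated 2,3-diaryl carbonyl ylides by fumarates and other electron-poor alkenes, and the use of metal-chelated 3-enoyl-2-oxazolidinones as dipolarophiles for carbonyl ylides. The tetrahydrofuran ring (O1, C2–C5) closes by an intermolecular concerted (3+2) cycloaddition in which C2–C3 and C4–C5 form in the same event. The C2/C5 trans relation comes from the exo,endo geometry of 9, the C3/C4 trans relation from the E-alkene, the 2,3- and 4,5-trans relations from the transition state in which each aryl group faces an alkene hydrogen rather than an acyl group, and the absolute sense from the two Mg-chelated, s-cis (S)-imides, whose isopropyl groups both cover the Cα-Re face so that 9 adds to the Si,Si face and gives 3R,4R (3S,4S after reduction). The step needs capture of 9 before it rotates to the exo,exo form, which the high concentration of a LUMO-lowered dipolarophile and the low temperature serve, and it needs one alkene face, which chelation serves because the unchelated anti-dipole conformer holds the isopropyl group far from the alkene and exposes the opposite face. Halide-free Mg(II) tempered by MeCN and a short dark contact time in flow protect the oxirane, and minor diastereomers are removed at this stage so that 10 goes on as a single stereoisomer.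

Step 6
Reactants: 10 all-trans bis-imide cycloadduct
Product: 11 [(2R,3S,4S,5R)-2,5-bis[4-(tert-butyldimethylsilyloxy)-3-methoxyphenyl]tetrahydrofuran-3,4-diyl]dimethanol
Conditions: LiBH4, THF, 0 °C to rt; aq. NH4Cl
Reagents that add atoms: none
Why: Reductive cleavage of N-acyloxazolidinones by LiBH4 (hydride attack at the exocyclic carbonyl) should give both primary alcohols and return the auxiliary, while C3/C4 are safe because the all-trans array is already the most stable one and aryl silyl ethers are inert to borohydride.

Step 7
Reactants: 11 bis-TBS diol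
Product: 12 (+)-neoolivil, (2R,3S,4S,5R)-2,5-bis(4-hydroxy-3-methoxyphenyl)-3,4-bis(hydroxymethyl)tetrahydrofuran
Conditions: TBAF, AcOH (1:1), THF, 0 °C
Reagents that add atoms: none
Why: Fluoride-induced desilylation of the aryl silyl ethers, buffered with acetic acid so that no free phenoxide can open the benzylic ether through a quinone methide, should release the target without touching any stereocentre.

Compound list
1 | vanillin | COc1cc(C=O)ccc1O | starting material
2 | 4-(tert-butyldimethylsilyloxy)-3-methoxybenzaldehyde | COc1cc(C=O)ccc1O[Si](C)(C)C(C)(C)C | intermediate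
3 | (E)-1,2-bis[4-(tert-butyldimethylsilyloxy)-3-methoxyphenyl]ethene | COc1cc(/C=C/c2ccc(O[Si](C)(C)C(C)(C)C)c(OC)c2)ccc1O[Si](C)(C)C(C)(C)C | intermediate
4 | (±)-trans-2,3-bis[4-(tert-butyldimethylsilyloxy)-3-methoxyphenyl]oxirane (racemate, 2S,3S enantiomer drawn) | COc1cc(ccc1O[Si](C)(C)C(C)(C)C)[C@@H]1O[C@H]1c1ccc(O[Si](C)(C)C(C)(C)C)c(OC)c1 | intermediate
5 | (S)-4-isopropyl-2-oxazolidinone | CC(C)[C@H]1COC(=O)N1 | starting material
6 | fumaryl chloride | ClC(=O)/C=C/C(=O)Cl | starting material
7 | lithium (S)-4-isopropyl-2-oxooxazolidin-3-ide (not isolated) | CC(C)[C@H]1COC(=O)[N-]1.[Li+] | intermediate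
8 | N,N'-fumaroylbis[(S)-4-isopropyloxazolidin-2-one] | O=C1OC[C@H](C(C)C)N1C(=O)/C=C/C(=O)N1[C@@H](C(C)C)COC1=O | intermediate
9 | exo,endo (sickle) carbonyl ylide ArCH=O(+)–CH(−)Ar, Ar = 4-TBSO-3-methoxyphenyl, one aryl anti and the other syn to the opposite ylide carbon (not isolated) | COc1cc(ccc1O[Si](C)(C)C(C)(C)C)/C=[O+]/[CH-]c1ccc(O[Si](C)(C)C(C)(C)C)c(OC)c1 | intermediate
10 | (4S,4'S)-3,3'-{[(2R,3R,4R,5R)-2,5-bis(4-tert-butyldimethylsilyloxy-3-methoxyphenyl)tetrahydrofuran-3,4-diyl]dicarbonyl}bis(4-isopropyloxazolidin-2-one), all-trans | COc1cc([C@@H]2O[C@@H](c3ccc(O[Si](C)(C)C(C)(C)C)c(OC)c3)[C@H](C(=O)N3[C@@H](C(C)C)COC3=O)[C@H]2C(=O)N2[C@@H](C(C)C)COC2=O)ccc1O[Si](C)(C)C(C)(C)C | intermediate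
11 | [(2R,3S,4S,5R)-2,5-bis(4-tert-butyldimethylsilyloxy-3-methoxyphenyl)tetrahydrofuran-3,4-diyl]dimethanol | COc1cc([C@@H]2O[C@@H](c3ccc(O[Si](C)(C)C(C)(C)C)c(OC)c3)[C@H](CO)[C@H]2CO)ccc1O[Si](C)(C)C(C)(C)C | intermediate
12 | (+)-neoolivil | COc1cc([C@@H]2O[C@@H](c3ccc(O)c(OC)c3)[C@H](CO)[C@H]2CO)ccc1O | target

Total step count: 7. Longest linear sequence: 6 (steps 1, 2, 3, 5, 6, 7).

Steps most likely to fail

Step 5. Mg(II) may rearrange the oxirane in the dark, and the ylide may rotate before capture. Light absorbed by the dipolarophile may isomerise its double bond, and discrimination between the alkene faces may be weak. The fallback takes absolute control out of the photochemical step. Setting out from 4, the irradiation is run without any Lewis acid in the presence of dimethyl fumarate, the classical partner for such ylides and cheap enough to be used at very high concentration. This should give racemic all-trans dimethyl 2,5-bis(4-tert-butyldimethylsilyloxy-3-methoxyphenyl)tetrahydrofuran-3,4-dicarboxylate F1. Reduction with LiAlH4 in THF at 0 °C should give the racemic bis-TBS diol F2. Preparative chromatography on a polysaccharide chiral stationary phase then separates the enantiomers, and the route is rejoined at 11.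

Step 3. The electron-rich oxirane may open or rearrange to a carbonyl compound during formation or isolation, and the arenes may be over-oxidised. The fallback builds the oxirane by C–C bond formation under basic conditions instead of by alkene oxidation. It sets out from 2, which NaBH4 reduces to 4-(tert-butyldimethylsilyloxy)-3-methoxybenzyl alcohol F3. PBr3 in Et2O at 0 °C then gives 4-(tert-butyldimethylsilyloxy)-3-methoxybenzyl bromide F4. Tetrahydrothiophene in acetone converts this into 1-[4-(tert-butyldimethylsilyloxy)-3-methoxybenzyl]tetrahydrothiophenium bromide F5. Deprotonation with LiHMDS in THF at −78 °C and addition of a second equivalent of 2 follow (sulfonium-ylide epoxidation of Johnson–Corey–Chaykovsky type). Reversible betaine formation should favour the trans-oxirane. The route is rejoined at 4, and step 2 is bypassed as well.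

Step 2. The silyl groups may be lost to the titanium and zinc chlorides at reflux, or the coupling may stop at the diol stage. The fallback replaces reductive carbonyl coupling by olefin metathesis. Setting out from 2, Wittig methylenation (Ph3P=CH2, THF) gives tert-butyl(2-methoxy-4-vinylphenoxy)dimethylsilane F6. Self-metathesis with the second-generation Grubbs catalyst in refluxing CH2Cl2 is driven by loss of gas and runs under neutral conditions. It should give the E-stilbene, and the route is rejoined at 3.

Further compounds
F1 | step 5 | (±)-dimethyl (2R*,3R*,4R*,5R*)-2,5-bis(4-tert-butyldimethylsilyloxy-3-methoxyphenyl)tetrahydrofuran-3,4-dicarboxylate (all-trans racemate, one enantiomer drawn) | COc1cc([C@@H]2O[C@@H](c3ccc(O[Si](C)(C)C(C)(C)C)c(OC)c3)[C@H](C(=O)OC)[C@H]2C(=O)OC)ccc1O[Si](C)(C)C(C)(C)C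
F2 | step 5 | (±)-[(2R*,3S*,4S*,5R*)-2,5-bis(4-tert-butyldimethylsilyloxy-3-methoxyphenyl)tetrahydrofuran-3,4-diyl]dimethanol (racemate, one enantiomer drawn) | COc1cc([C@@H]2O[C@@H](c3ccc(O[Si](C)(C)C(C)(C)C)c(OC)c3)[C@H](CO)[C@H]2CO)ccc1O[Si](C)(C)C(C)(C)C
F3 | step 3 | 4-(tert-butyldimethylsilyloxy)-3-methoxybenzyl alcohol | COc1cc(CO)ccc1O[Si](C)(C)C(C)(C)C
F4 | step 3 | 4-(tert-butyldimethylsilyloxy)-3-methoxybenzyl bromide | COc1cc(CBr)ccc1O[Si](C)(C)C(C)(C)C
F5 | step 3 | 1-[4-(tert-butyldimethylsilyloxy)-3-methoxybenzyl]tetrahydrothiophenium bromide | COc1cc(C[S+]2CCCC2)ccc1O[Si](C)(C)C(C)(C)C.[Br-]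
F6 | step 2 | tert-butyl(2-methoxy-4-vinylphenoxy)dimethylsilane | C=Cc1ccc(O[Si](C)(C)C(C)(C)C)c(OC)c1
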